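**Plan**

- Locants: ring A is C1–C5 plus C10, ring B is C5–C10. C1 bears the side chain, C4 and C11 are the carbinol carbons, C10 is the methylated fusion carbon, C9' is the benzylic carbon.
- Enabling feature: in ring B the carbinol carbon C11 sits on C7 next to the methylene C8. The unit C8–C7–C11(OH) is what is left when an aldehyde carbon C8 bonds to C7 of a C7=C11 prenyl alkene and water adds to C11.
- Retrosynthesis: cut the three aryl O–CH3 bonds and the two aryl–CHO bonds, then C9'–CH2 (isobutyl arm) and C9'–aryl, then C4–CH3. Return an oxygen to C8, cut C7–C8 and C11–OH (retro-Prins) to a ring A keto aldehyde, then cut C5–C6 (prenyl) and C10–C9 (vinyl) back to Hagemann's ester.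
- Forward: ring A is Hagemann's ester, armed at C10 and C5. Ring B closes by Prins cyclisation with hydration. Then follow C8 deoxygenation, C4 methylation, aryl addition at C9', methallylation and hydrogenation, double formylation and O-demethylation.
- Stereochemistry: C10 relative to C1 from cuprate addition anti to the ester. C5 by equilibration and separation, with the absolute series fixed by resolution at the same stage. C7 from the chair transition state of the Prins step. C4 from equatorial attack anti to the axial C10 methyl. C9' from capture of the benzylic cation anti to C10.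

Key step: step 5

Assumption: commercial 1 is racemic, so the enantiomers are separated at 6; which enantiomer belongs to the target series would be settled later by anomalous-dispersion X-ray analysis of the dibromide 21.

Remark: the C8 hydroxyl of 10 is drawn equatorial, as expected; either C8 epimer serves because this oxygen is removed in step 7.

**Step 1**
Reactants: 1 Hagemann's ester (racemic), 2 vinylmagnesium bromide, 3 prenyl bromide
Product: 5 racemic prenylated vinyl keto ester (both C5 epimers), via bromomagnesium enolate 4 (not isolated)
Conditions: 2 (1.4 equiv, added slowly), CuBr·SMe2 (10 mol%), THF, −30 °C; then 3 (2 equiv), DMPU, −30 → 20 °C; aq. NH4Cl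
Reagents that add atoms: none
Why: Copper-catalysed 1,4-addition of the vinyl Grignard reagent to the β-methyl enone should take place anti to the pseudoaxial ester on the neighbouring carbon, which sets the quaternary C10 relative to C1, and the magnesium enolate so formed is regiodefined toward C5 and is C-alkylated there by the allylic bromide (tandem conjugate addition–enolate alkylation); the C5 configuration is not relied on here because step 2 corrects it.

**Step 2**
Reactants: 5 racemic prenylated vinyl keto ester
Product: 6 keto ester with prenyl trans to vinyl (single enantiomer)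
Conditions: NaOEt (0.2 equiv), EtOH, 20 °C; then preparative SFC on amylose tris(3,5-dimethylphenylcarbamate), CO2/MeOH; the C5 epimer of the same enantiomeric series goes back to the base treatment
Reagents that add atoms: none
Why: Epimerisation through the ketone enolate interconverts only the C5 epimers (C10 is quaternary and the ester α-hydrogen at C1 is several orders of magnitude less acidic), so the epimer with prenyl trans to vinyl can be collected and the other recycled while the chiral phase separates the enantiomers (equilibration followed by chromatographic resolution); no thermodynamic bias is assumed, since an equatorial group beside the quaternary C10 is gauche to both of its substituents.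

**Step 3**
Reactants: 6 keto ester with prenyl trans to vinyl
Product: 8 keto alcohol, via catechol boronate 7 (not isolated)
Conditions: catecholborane (1.5 equiv), RhCl(PPh3)3 (2 mol%), THF, 0 → 20 °C; then 30% H2O2, pH 8 phosphate buffer, 0 °C; used at once in step 4
Reagents that add atoms: hydrogen peroxide, OO (oxygen on C8); catecholborane, B1Oc2ccccc2O1 (boron and catechol atoms of 7 only)
Why: Rhodium-catalysed hydroboration with catecholborane places boron on the terminal carbon of the monosubstituted alkene much faster than the borane reduces the ketone and leaves the trisubstituted prenyl alkene and the ester alone, and buffered peroxide oxidation of the C–B bond gives the primary alcohol (hydroboration–oxidation) with no new stereocentre and no base strong enough to epimerise C5.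

**Step 4**
Reactants: 8 keto alcohol
Product: 9 keto aldehyde
Conditions: tetrapropylammonium perruthenate (5 mol%), N-methylmorpholine N-oxide (1.5 equiv), 4 Å molecular sieves, CH2Cl2, 20 °C
Reagents that add atoms: none
Why: Perruthenate-catalysed (Ley–Griffith) oxidation converts the primary alcohol into the aldehyde under neutral, anhydrous conditions that should neither over-oxidise nor epimerise C5, and the ketone, ester and alkene are inert.

**Step 5**
Reactants: 9 keto aldehyde
Product: 10 trans-decalone diol ester
Conditions: 0.5 M aq. H2SO4/THF (1:1), 45 °C
Reagents that add atoms: water, O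
Why: The protonated C8 aldehyde is attacked by C7 of the trisubstituted C7=C11 alkene (Prins, carbonyl–olefin cyclisation), the charge settles on tertiary C11 and water adds there, so one C–C bond, ring B and the C11 carbinol arise together; the closest known case is the dilute-acid cyclisation of citronellal to p-menthane-3,8-diol. Ring B (C5–C10) closes in the 6-exo mode with respect to both π bonds, C11 and the carbonyl oxygen staying outside the new ring, through a chair transition state trans-fused to the chair of ring A. C7 is controlled by this chair: the two arms sit trans-diequatorial on C5 and C10, the C10 methyl is axial, and the reacting alkene carbon carries C11 equatorially, cis to that methyl; C8 is controlled by the same axial methyl, which keeps the carbonyl oxygen equatorial, and this centre is deleted in step 7 in any case. The step needs Markovnikov regioselectivity, secured by the prenyl group (six-membered ring and tertiary cation against seven-membered ring and secondary cation), and chemoselectivity for the aldehyde, secured because the C4 ketone could reach the alkene only through a four- or five-membered ring and because enolisation at C3 or C5 is slow in dilute acid at this temperature, which also preserves the C5 configuration.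

**Step 6**
Reactants: 10 trans-decalone diol ester
Product: 11 C8 O-phenyl thionocarbonate
Conditions: PhOC(S)Cl (1.3 equiv), pyridine, CH2Cl2, 0 → 20 °C
Reagents that add atoms: O-phenyl chlorothionoformate, S=C(Cl)Oc1ccccc1
Why: Thioacylation of the secondary C8 hydroxyl is the first half of a Barton–McCombie deoxygenation; the tertiary C11 hydroxyl is too hindered to be acylated under these conditions, the ketone and ester are inert, and no stereocentre is changed.

**Step 7**
Reactants: 11 C8 O-phenyl thionocarbonate
Product: 12 C8-deoxy keto ester
Conditions: Bu3SnH (1.5 equiv), AIBN (0.2 equiv), toluene, 90 °C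
Reagents that add atoms: none
Why: In the Barton–McCombie radical chain the stannyl radical adds to the thiocarbonyl sulfur, the C8–O bond fragments and the secondary C8 radical takes hydrogen from Bu3SnH, so C8 becomes a methylene group (its stereocentre disappears) while the ketone, ester and tertiary alcohol survive.

**Step 8**
Reactants: 12 C8-deoxy keto ester
Product: 13 C4 methyl carbinol ester
Conditions: MeMgBr (3.5 equiv), CeCl3 (3.5 equiv), THF, −78 °C; aq. NH4Cl
Reagents that add atoms: methylmagnesium bromide, C[Mg]Br
Why: The organocerium reagent formed from MeMgBr and CeCl3 adds to the hindered, enolisable C4 ketone in preference to the ester (chemoselective 1,2-addition) and approaches along the equatorial trajectory anti to the axial C10 methyl, which should give the axial C4 hydroxyl cis to that methyl with the new methyl equatorial, as in the target.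

**Step 9**
Reactants: 13 C4 methyl carbinol ester
Product: 14 triol
Conditions: LiAlH4 (2 equiv), THF, 0 → 40 °C; then H2O
Reagents that add atoms: none
Why: Hydride reduction of the ester with LiAlH4 gives the primary alcohol at C1 without touching the tertiary alcohols or any stereocentre.

**Step 10**
Reactants: 14 triol
Product: 15 dihydroxy aldehyde
Conditions: tetrapropylammonium perruthenate (5 mol%), N-methylmorpholine N-oxide (1.5 equiv), 4 Å molecular sieves, CH2Cl2, 20 °C
Reagents that add atoms: none
Why: The same perruthenate (Ley–Griffith) oxidation acts only on the primary hydroxyl, the two others being tertiary, and its neutral conditions should keep the epimerisable C1 centre.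

**Step 11**
Reactants: 15 dihydroxy aldehyde, 16 1,3,5-trimethoxybenzene
Product: 18 benzylic alcohol (both C9' epimers), via 2,4,6-trimethoxyphenyllithium 17 (not isolated)
Conditions: 16 (4 equiv), n-BuLi (3.6 equiv), THF, 0 → 20 °C; then 15, −78 → 0 °C; aq. NH4Cl
Reagents that add atoms: n-butyllithium, [Li]CCCC (lithium atom of 17 only)
Why: Deprotonation of 16 between two methoxy groups (directed ortho-lithiation) gives the aryllithium, which adds to the aldehyde once the excess reagent has deprotonated the two tertiary hydroxyls (1,2-addition); the new C9' carbinol centre is formed without control because it is erased by ionisation in step 12.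

**Step 12**
Reactants: 18 benzylic alcohol
Product: 19 C9' methallyl compound
Conditions: methallyltrimethylsilane (3 equiv), Bi(OTf)3 (5 mol%), CH2Cl2, −40 → 0 °C
Reagents that add atoms: methallyltrimethylsilane, C=C(C)C[Si](C)(C)C
Why: In this SN1-type Hosomi–Sakurai allylation the Lewis acid should ionise only the benzylic hydroxyl, whose cation is stabilised by three ortho/para methoxy groups, and the allylsilane should attack the planar cation in the conformer with C1–H eclipsing the aryl plane (least allylic 1,3-strain) from the face opposite the quaternary C10, which corresponds to the C9' configuration of the target.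

**Step 13**
Reactants: 19 C9' methallyl compound
Product: 20 C9' isobutyl compound
Conditions: H2 (1 atm), 10% Pd/C, EtOAc, 20 °C
Reagents that add atoms: none
Why: Heterogeneous hydrogenation saturates the 1,1-disubstituted alkene to the isobutyl group; the arene, the benzylic C–C bonds and the alcohols are not affected and no stereocentre is formed.

**Step 14**
Reactants: 20 C9' isobutyl compound
Product: 21 aryl dibromide
Conditions: N-bromosuccinimide (2.1 equiv), MeCN, 0 °C
Reagents that add atoms: N-bromosuccinimide, O=C1CCC(=O)N1Br
Why: Electrophilic aromatic bromination takes place at the only two free ring positions, each activated by two ortho and one para methoxy group, under conditions that leave the tertiary alcohols alone.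

**Step 15**
Reactants: 21 aryl dibromide
Product: 23 dialdehyde tri-O-methyl ether, via tetralithiated intermediate 22 (not isolated)
Conditions: MeLi (2.1 equiv), THF, −78 °C; t-BuLi (4.4 equiv), −78 °C; DMF (excess), −78 → 0 °C; aq. NH4Cl
Reagents that add atoms: N,N-dimethylformamide, CN(C)C=O; methyllithium, [Li]C, and tert-butyllithium, [Li]C(C)(C)C (lithium atoms of 22 only)
Why: MeLi first converts the two hydroxyls into lithium alkoxides so that no proton source remains, t-BuLi then carries out a double bromine–lithium exchange to an aryl dianion stabilised by the flanking methoxy groups, and DMF formylates both positions (halogen–metal exchange and formylation).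

**Step 16**
Reactants: 23 dialdehyde tri-O-methyl ether
Product: 24 target compound
Conditions: NaSEt (12 equiv), DMF, 130 °C; then 1 M HCl
Reagents that add atoms: none
Why: Thiolate cleaves the three aryl methyl ethers by SN2 attack at the methyl carbons, each phenoxide leaving group being stabilised by ortho and para formyl groups, while the tertiary alcohols, the aldehydes and all stereocentres should be untouched (nucleophilic O-demethylation).

**Compound list**

1 | Hagemann's ester, ethyl 2-methyl-4-oxocyclohex-2-ene-1-carboxylate (racemic) | CCOC(=O)C1CCC(=O)C=C1C | starting material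
2 | vinylmagnesium bromide | C=C[Mg]Br | starting material
3 | prenyl bromide (1-bromo-3-methylbut-2-ene) | CC(C)=CCBr | starting material
4 | ethyl 4-(bromomagnesiooxy)-2-methyl-2-vinylcyclohex-3-ene-1-carboxylate, vinyl trans to ester (racemic, one enantiomer drawn) | CCOC(=O)[C@H]1CCC(O[Mg]Br)=C[C@]1(C)C=C | intermediate (not isolated)
5 | ethyl 2-methyl-3-(3-methylbut-2-en-1-yl)-4-oxo-2-vinylcyclohexane-1-carboxylate, ester cis to methyl, both epimers at the prenyl-bearing carbon C5 (racemic, one enantiomer drawn) | CCOC(=O)[C@H]1CCC(=O)C(CC=C(C)C)[C@]1(C)C=C | intermediate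
6 | the same keto ester as one stereoisomer: ester cis to the C10 methyl, C5 prenyl trans to the C10 vinyl group | CCOC(=O)[C@H]1CCC(=O)[C@@H](CC=C(C)C)[C@]1(C)C=C | intermediate
7 | ethyl 2-[2-(1,3,2-benzodioxaborol-2-yl)ethyl]-2-methyl-3-(3-methylbut-2-en-1-yl)-4-oxocyclohexane-1-carboxylate, configuration as 6 | CCOC(=O)[C@H]1CCC(=O)[C@@H](CC=C(C)C)[C@]1(C)CCB2Oc3ccccc3O2 | intermediate (not isolated)
8 | ethyl 2-(2-hydroxyethyl)-2-methyl-3-(3-methylbut-2-en-1-yl)-4-oxocyclohexane-1-carboxylate, configuration as 6 | CCOC(=O)[C@H]1CCC(=O)[C@@H](CC=C(C)C)[C@]1(C)CCO | intermediate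
9 | ethyl 2-methyl-3-(3-methylbut-2-en-1-yl)-4-oxo-2-(2-oxoethyl)cyclohexane-1-carboxylate; C5 prenyl trans to the C10 CH2CHO arm, ester cis to the C10 methyl | CCOC(=O)[C@H]1CCC(=O)[C@@H](CC=C(C)C)[C@]1(C)CC=O | intermediate
10 | ethyl 8-hydroxy-7-(2-hydroxypropan-2-yl)-10-methyl-4-oxo-trans-decalin-1-carboxylate (locants of the plan); ester and C7 group equatorial and cis to the C10 methyl, C8 hydroxyl equatorial | CCOC(=O)[C@H]1CCC(=O)[C@H]2C[C@@H](C(C)(C)O)[C@H](O)C[C@]12C | intermediate
11 | C8 O-phenyl thionocarbonate of 10 | CCOC(=O)[C@H]1CCC(=O)[C@H]2C[C@@H](C(C)(C)O)[C@H](OC(=S)Oc3ccccc3)C[C@]12C | intermediate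
12 | ethyl 7-(2-hydroxypropan-2-yl)-10-methyl-4-oxo-trans-decalin-1-carboxylate | CCOC(=O)[C@H]1CCC(=O)[C@H]2C[C@@H](C(C)(C)O)CC[C@]12C | intermediate
13 | ethyl 4-hydroxy-7-(2-hydroxypropan-2-yl)-4,10-dimethyl-trans-decalin-1-carboxylate; C4 hydroxyl axial, cis to the C10 methyl | CCOC(=O)[C@H]1CC[C@@](C)(O)[C@H]2C[C@@H](C(C)(C)O)CC[C@]12C | intermediate
14 | 1-(hydroxymethyl)-7-(2-hydroxypropan-2-yl)-4,10-dimethyl-trans-decalin-4-ol | OC[C@H]1CC[C@@](C)(O)[C@H]2C[C@@H](C(C)(C)O)CC[C@]12C | intermediate
15 | 4-hydroxy-7-(2-hydroxypropan-2-yl)-4,10-dimethyl-trans-decalin-1-carbaldehyde | O=C[C@H]1CC[C@@](C)(O)[C@H]2C[C@@H](C(C)(C)O)CC[C@]12C | intermediate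
16 | 1,3,5-trimethoxybenzene | COc1cc(OC)cc(OC)c1 | starting material
17 | 2,4,6-trimethoxyphenyllithium | [Li]c1c(OC)cc(OC)cc1OC | intermediate (not isolated)
18 | [4-hydroxy-7-(2-hydroxypropan-2-yl)-4,10-dimethyl-trans-decalin-1-yl](2,4,6-trimethoxyphenyl)methanol, both C9' epimers | OC(c1c(OC)cc(OC)cc1OC)[C@H]1CC[C@@](C)(O)[C@H]2C[C@@H](C(C)(C)O)CC[C@]12C | intermediate
19 | 7-(2-hydroxypropan-2-yl)-4,10-dimethyl-1-[3-methyl-1-(2,4,6-trimethoxyphenyl)but-3-en-1-yl]-trans-decalin-4-ol, C9' as in the target | C=C(C)C[C@@H](c1c(OC)cc(OC)cc1OC)[C@H]1CC[C@@](C)(O)[C@H]2C[C@@H](C(C)(C)O)CC[C@]12C | intermediate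
20 | 7-(2-hydroxypropan-2-yl)-4,10-dimethyl-1-[3-methyl-1-(2,4,6-trimethoxyphenyl)butyl]-trans-decalin-4-ol | CC(C)C[C@@H](c1c(OC)cc(OC)cc1OC)[C@H]1CC[C@@](C)(O)[C@H]2C[C@@H](C(C)(C)O)CC[C@]12C | intermediate
21 | 3',5'-dibromo derivative of 20 | CC(C)C[C@@H](c1c(OC)c(Br)c(OC)c(Br)c1OC)[C@H]1CC[C@@](C)(O)[C@H]2C[C@@H](C(C)(C)O)CC[C@]12C | intermediate
22 | 3',5'-dilithio dilithium dialkoxide derived from 21 | CC(C)C[C@@H](c1c(OC)c([Li])c(OC)c([Li])c1OC)[C@H]1CC[C@@](C)(O[Li])[C@H]2C[C@@H](C(C)(C)O[Li])CC[C@]12C | intermediate (not isolated)
23 | 5-{1-[4-hydroxy-7-(2-hydroxypropan-2-yl)-4,10-dimethyl-trans-decalin-1-yl]-3-methylbutyl}-2,4,6-trimethoxybenzene-1,3-dicarbaldehyde | CC(C)C[C@@H](c1c(OC)c(C=O)c(OC)c(C=O)c1OC)[C@H]1CC[C@@](C)(O)[C@H]2C[C@@H](C(C)(C)O)CC[C@]12C | intermediate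
24 | 2,4,6-trihydroxy-5-{1-[4-hydroxy-7-(2-hydroxypropan-2-yl)-4,10-dimethyl-trans-decalin-1-yl]-3-methylbutyl}benzene-1,3-dicarbaldehyde (CNP0409870.6) | CC(C)C[C@@H](c1c(O)c(C=O)c(O)c(C=O)c1O)[C@H]1CC[C@@](C)(O)[C@H]2C[C@@H](C(C)(C)O)CC[C@]12C | target

**Step count and risks**

Total step count: 16. Longest linear sequence: 16 steps (from 1 to 24; the aryllithium from 16 is made inside step 11).

Steps most likely to fail:

1. Step 12. The allylsilane may capture the benzylic cation with poor facial selectivity, or the acid may also ionise the tertiary hydroxyls. The fallback sets out from 18 and exchanges the order in which the two C9' substituents arrive. Perruthenate oxidation (tetrapropylammonium perruthenate, N-methylmorpholine N-oxide) gives the aryl ketone F2. Isobutylmagnesium bromide with CeCl3 in THF at −78 °C gives the tertiary benzylic alcohol F3. Ionisation with BF3·OEt2 in the presence of Et3SiH at −78 °C then delivers hydride to the tertiary cation and rejoins the route at 20. This helps above all if the allylation favours the wrong epimer, because hydride then enters where the carbon nucleophile did and the C9' configuration is inverted.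

2. Step 5. The aldehyde may be diverted by enolisation of the C4 ketone (aldol closure or C5 epimerisation), or the C11 cation may lose a proton instead of taking up water. The fallback sets out from 9 and closes the same C7–C8 bond and the same ring as a concerted carbonyl-ene reaction (Me2AlCl, CH2Cl2, −78 °C). This has no free cation and no Brønsted acid, and should give the isopropenyl homoallylic alcohol F1. A Mukaiyama hydration (Co(acac)2, PhSiH3, O2, i-PrOH) then places the hydroxyl on C11 and rejoins the route at 10.

3. Step 15. The second bromine–lithium exchange may stay incomplete, or an aryllithium may be protonated before formylation, so that only one formyl group is introduced. The fallback sets out from 21 and avoids aryl anions. A Suzuki–Miyaura coupling with potassium vinyltrifluoroborate (Pd(OAc)2, SPhos, K2CO3, toluene/H2O, 90 °C) gives the divinylarene F4. Lemieux–Johnson cleavage (OsO4 cat., NaIO4, 2,6-lutidine, dioxane/H2O) of both vinyl groups rejoins the route at 23.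

**Further compounds**

F1 | step 5 | ethyl 8-hydroxy-10-methyl-4-oxo-7-(prop-1-en-2-yl)-trans-decalin-1-carboxylate, configuration as 10 | CCOC(=O)[C@H]1CCC(=O)[C@H]2C[C@@H](C(C)=C)[C@H](O)C[C@]12C
F2 | step 12 | [4-hydroxy-7-(2-hydroxypropan-2-yl)-4,10-dimethyl-trans-decalin-1-yl](2,4,6-trimethoxyphenyl)methanone | O=C(c1c(OC)cc(OC)cc1OC)[C@H]1CC[C@@](C)(O)[C@H]2C[C@@H](C(C)(C)O)CC[C@]12C
F3 | step 12 | 1-[4-hydroxy-7-(2-hydroxypropan-2-yl)-4,10-dimethyl-trans-decalin-1-yl]-3-methyl-1-(2,4,6-trimethoxyphenyl)butan-1-ol, both carbinol epimers | CC(C)CC(O)(c1c(OC)cc(OC)cc1OC)[C@H]1CC[C@@](C)(O)[C@H]2C[C@@H](C(C)(C)O)CC[C@]12C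
F4 | step 15 | 3',5'-divinyl analogue of 21 (vinyl in place of each bromine) | CC(C)C[C@@H](c1c(OC)c(C=C)c(OC)c(C=C)c1OC)[C@H]1CC[C@@](C)(O)[C@H]2C[C@@H](C(C)(C)O)CC[C@]12C
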